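# Proposed synthesis of serpyllin (5-hydroxy-7,8-dimethoxy-2-(2,3,4-trimethoxyphenyl)-4H-chromen-4-one)

## Structural features

Serpyllin (7) is a flavone: benzene ring A is fused through C4a–C8a to 4H-pyran-4-one ring C, which carries the 2,3,4-trimethoxyphenyl ring B on C2 through the single C2–C1′ bond. Ring A is oxygenated at every position except C6 (5-OH, 7-OCH3, 8-OCH3 and the ring oxygen O1 on C8a), and ring B has three contiguous methoxy groups, one of them ortho to the inter-ring bond. The molecule has no stereocentre, so nothing has to be set in relative or absolute configuration; the difficulty is regiochemical. Two things must be decided: which of the two ring-A oxygens ortho to the acyl-bearing C4a becomes O1 (this separates the 5,7,8- from the isomeric 5,6,7-pattern), and how the single phenol on C5 is kept apart from five methyl ethers. The sensitive points are the electron-rich, oxidisable rings, the 5-hydroxy-4-keto chelate (which in hot acid can let ring C open and reclose through the other ortho oxygen), and an air-sensitive 5,8-dihydroxy (hydroquinone) intermediate on the way. The key step uses the para relation of the oxygens on C5 and C8: ring A is a 1,4-benzoquinone in reduced, methylated form, and at the quinone level C8a, which is β to both the C5 and the C4 carbonyl, is an electrophile that can take up O1, the reverse of the usual polarity in which a phenolic O1 attacks C2.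

## Logic of the disconnections

**7 ⇒ 6.** The bond cut is the O–CH3 bond on the C8 oxygen. It is cut there because the two free hydroxyls of 6 are not alike: the one on C5 is tied to the C4 carbonyl by a hydrogen bond, the one on C8 is not, so one methyl group can be placed without protecting groups. The gain is that 6 has both para oxygens of ring A free, which is what a ring closure at the quinone oxidation level delivers. The demand on the forward step is methylation at O8 only, on a hydroquinone that base and air together would oxidise.

**6 ⇒ 3 (through 5 and 4).** The bond cut is O1–C8a, the aryl carbon–oxygen bond of ring C. In the same retrosynthetic operation ring A is taken to the quinone level and then back to a methylated arene: 6 and 5 differ by two electrons and two protons, 5 and 4 by the O1–C8a bond, and 4 and 3 by two O-methyl groups on the C5 and C8 oxygens. The cut is made there because only at the oxidation level of 4 is C8a an electrophile and O1, as an enol oxygen, a nucleophile within reach. The gain is large: ring C is opened, no ring-A phenol has to be differentiated beforehand, and ring A becomes a 2,4,5-trimethoxyphenyl group whose substitution pattern already encodes the 5,7,8-oxygenation. The demand is that the oxidant attacks ring A and not ring B or the enolised diketone, and that closure takes place at C8a through O1 only.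

**3 ⇒ 1 + 2.** The bond cut is the future C2–C3 bond, between the central methylene carbon and the carbonyl carbon attached to ring B. This is the retron of a Claisen condensation and divides 3 into two aromatic building blocks of equal size, each with all its methoxy groups in place. The gain is full convergence from two catalogue compounds. The demand is that the enolate of 1 is acylated by the electron-rich, ortho-substituted ester 2 faster than it condenses with itself, and that enough base is present to hold the product as its diketonate.

## Other disconnections considered

**Alternative 1:** Biomimetic Claisen folding of a polyketide chain.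
- **Cut:** inside ring A, between the acyl-bearing carbon and a neighbouring oxygenated carbon (C4a–C8a, which in a symmetric phloroglucinol is the same as C4a–C5). This leads back to methyl (E)-3,5,7-trioxo-9-(2,3,4-trimethoxyphenyl)non-8-enoate A1.
- **Forward key step:** Mg(OCH3)2 would chelate the polycarbonyl chain and the carbanion at C6 would attack the ester carbonyl C1 (Claisen cyclisation). After enolisation this would give (E)-1-(2,4,6-trihydroxyphenyl)-3-(2,3,4-trimethoxyphenyl)prop-2-en-1-one A2. Oxidative cyclisation (I2, DMSO) would then give 5,7-dihydroxy-2-(2,3,4-trimethoxyphenyl)-4H-chromen-4-one A3.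
- **In favour:** the ring closure follows the logic of chalcone biosynthesis, needs no oxidant, and builds the aromatic ring from an acyclic chain with no ambiguity about where the three oxygens sit.
- **Against:**
  - A2 and A3 lack the oxygen on C8. It would have to be introduced late (for example by Elbs persulfate hydroxylation para to the 5-OH after 7-O-methylation) to reach 6, after which the same final methylation as in the chosen plan would still be needed.
  - A1 is not purchasable and would need several steps of polyanion chemistry.
  - The chain of A1 can also fold by aldol condensation or close to a pyranone.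
- **Comparison:**
  - Structure: the chosen plan installs the complete 5,7,8-oxygenation in the ring-closing step; Alternative 1 leaves it incomplete.
  - Mechanism: Alternative 1 is the better, because Claisen cyclisation of triketo esters to acylphloroglucinols is an established reaction type and the chosen key step is not.
  - Step economy: three steps for the chosen plan against roughly eight or more.

**Alternative 2:** Palladium-catalysed carbonylative annulation.
- **Cut:** three bonds of ring C (C4a–C4, C4–C3 and O1–C2), giving 2-iodo-3,5,6-trimethoxyphenol A4, CO and 1-ethynyl-2,3,4-trimethoxybenzene A5.
- **Forward key step:** with PdCl2(PPh3)2 in Et2NH, zerovalent palladium would insert into the C–I bond, CO would insert, the acyl palladium species would couple with the alkyne to an ynone, and the amine would mediate 6-endo addition of the phenol. The product would be 5,7,8-trimethoxy-2-(2,3,4-trimethoxyphenyl)-4H-chromen-4-one A6. One further step, selective cleavage of the 5-methoxy group with BCl3, would give 7.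
- **In favour:** it is the most convergent plan, the reaction type is established for flavones from ortho-iodophenols, and the position of iodine fixes the ring-A pattern beyond doubt.
- **Against:**
  - A4 is not a commodity chemical; it needs a regioselective iodination of a phenol that itself has to be made.
  - The iodide of A4 is flanked by two ortho substituents on a very electron-rich ring, which slows oxidative addition.
  - A5 must be prepared from the aldehyde.
  - Five-membered (aurone) closure can compete with the 6-endo closure.
  - CO gas and a palladium catalyst are required.
- **Comparison:**
  - Structure: both plans fix the regiochemistry of ring A unambiguously; here the end game is a demethylation, in the chosen plan a methylation, and the two are of equal reliability.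
  - Mechanism: Alternative 2 is the better on precedent and on convergence.
  - Step economy: once the preparation of A4 and A5 is counted it needs about six operations (longest linear sequence about four), against three from catalogue compounds.

**Alternative 3:** Ring A last, by Claisen benzannulation on a pyranone.
- **Cut:** C5–C6 of ring A, leading back to methyl 2-(1-methoxy-2-oxopropyl)-4-oxo-6-(2,3,4-trimethoxyphenyl)-4H-pyran-3-carboxylate A7.
- **Forward key step:** LiN(SiMe3)2 would generate the methyl ketone enolate, whose carbon (C6) would attack the ester carbonyl (C5) in a Dieckmann-type closure. Enolisation of the resulting cyclic diketone would give 5,7-dihydroxy-8-methoxy-2-(2,3,4-trimethoxyphenyl)-4H-chromen-4-one A8. Methylation of the 7-OH would finish 7.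
- **In favour:**
  - The 8-methoxy group is carried in from the start, and each ring-A oxygen comes from a different carbonyl, so no isomer problem arises.
  - A8 is a resorcinol, not a hydroquinone, and is therefore not air-sensitive.
  - Its final step, methylation of the acidic 7-OH next to a chelated 5-OH, is at least as selective as the final step of the chosen plan. On this point Alternative 3 is the equal or the better.
- **Against:**
  - A7 is a densely functionalised pyranone that would itself take several steps.
  - The proton on the methoxy-bearing carbon of A7 is more acidic than the methyl protons, so the closure would have to run through a dianion.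
  - 4-Pyranones are opened by strong bases and nucleophiles.
- **Comparison:**
  - Structure: both plans end with one O-methylation of a dihydroxyflavone.
  - Mechanism: the closure is of a known type but on an unusual substrate; the chosen key step is of an untested type on a simple substrate.
  - Step economy: the chosen plan is clearly shorter.

Key step: step 2

## Remarks before the steps

- The structures of 3, 6 and 7 were checked atom by atom. C2 and C5 of the 2,4,5-trimethoxyphenyl ring of 3 become C5 and C8, its C6 becomes C8a and its C4 becomes C7; the ring-B carbonyl oxygen becomes O1. Everything is consistent with the target and no structure needs correction.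
- One change is made to the stoichiometry of the key step. Slightly more than four equivalents of tetravalent cerium are used instead of two. Product 6 is a hydroquinone that the intermediate acylquinone 4 could otherwise oxidise, and reduced 4 would be free to close through the wrong oxygen. With excess oxidant everything is carried to 5, which is reduced to 6 in the work-up.
- Assumption on mechanism: in the oxidative demethylation the aryl–oxygen bonds are taken to break, so the two quinone oxygens (later the C5 and C8 oxygens) come from water and the methoxy groups leave as methanol.
- Conjugate bases (enolates, phenoxides) are treated as ionised forms of the numbered compounds and carry no number of their own.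
- 1 and 2 are taken as catalogue compounds.

## Route

Step 1
Reactants: 1 1-(2,4,5-trimethoxyphenyl)ethanone; 2 methyl 2,3,4-trimethoxybenzoate
Product: 3 1-(2,4,5-trimethoxyphenyl)-3-(2,3,4-trimethoxyphenyl)propane-1,3-dione
Conditions: LiN(SiMe3)2 (2.5 equiv), THF, −78 °C, 1 h; 2 (1.1 equiv), −78 → 23 °C, then 40 °C; AcOH quench
Reagents that add atoms: none
Why: Crossed Claisen condensation (acylation of a ketone enolate by a non-enolisable ester): only 1 can form an enolate, 2 cannot self-condense, and the excess amide base turns 3 into its chelated lithium diketonate, which pulls the equilibrium forward and blocks a second acylation; the six aryl methyl ethers are inert to the base.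

Step 2
Reactants: 3 1-(2,4,5-trimethoxyphenyl)-3-(2,3,4-trimethoxyphenyl)propane-1,3-dione
Product: 6 5,8-dihydroxy-7-methoxy-2-(2,3,4-trimethoxyphenyl)-4H-chromen-4-one, via acylquinone 4 (not isolated), via chromenetrione 5 (not isolated)
Conditions: (NH4)2Ce(NO3)6 (4.4 equiv), MeCN–H2O 3:1, 0 → 23 °C (3 added to the oxidant); then EtOAc, aq. Na2S2O4, 23 °C
Reagents that add atoms: water, O
Why: Proposed new method: tetravalent cerium takes two electrons from ring A of 3, the only ring with a para-dimethoxy pair, water adds at the two ipso carbons and two molecules of methanol leave, which gives acylquinone 4 (oxidative demethylation; the two new carbonyl oxygens come from water). In 4 the ring CH next to the acyl-bearing carbon, the future C8a, is β to the future C5 carbonyl and to the side-chain carbonyl and is the most electrophilic carbon; the enol oxygen on the ring-B side of the diketone adds to it through a six-membered transition state, a 6-endo-trig oxa-Michael addition that forms O1–C8a and closes ring C, and tautomerisation gives the aromatic hydroquinone 6. The excess oxidant takes this first-formed 6 on to chromenetrione 5, so that 4 is never left to be reduced by 6 to a hydroquinone that could close through the wrong oxygen, and Na2S2O4 in the work-up returns 5 to 6. The closest known reaction types are the oxidative demethylation of para-dimethoxyarenes to quinones by (NH4)2Ce(NO3)6 and the closure of oxygen nucleophiles onto acylquinones, as in xanthone formation from oxidised 2-hydroxybenzophenones; ring C of a flavone has not been closed in this way. No stereocentre is formed. The step needs oxidation of ring A ahead of ring B and of the enolised diketone, which rests on ring A being the more electron-rich ring and the only one that can collapse to a quinone, helped by 0 °C and a short contact time. It also needs closure at C8a by O1 alone, which the tether secures: the central carbon or the nearer carbonyl oxygen would have to form a four-membered ring, and addition of O1 to the quinone carbonyl carbon is reversible.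

Step 3
Reactants: 6 5,8-dihydroxy-7-methoxy-2-(2,3,4-trimethoxyphenyl)-4H-chromen-4-one
Product: 7 serpyllin, 5-hydroxy-7,8-dimethoxy-2-(2,3,4-trimethoxyphenyl)-4H-chromen-4-one
Conditions: (CH3O)2SO2 (1.05 equiv), K2CO3 (1.2 equiv), degassed acetone, Ar, 23 → 40 °C
Reagents that add atoms: dimethyl sulfate, COS(=O)(=O)OC
Why: Chemoselective O-methylation of a phenoxide (Williamson-type SN2 on dimethyl sulfate): the 5-OH is held in a six-membered hydrogen bond to the C4 carbonyl and is neither deprotonated nor alkylated by K2CO3 at this temperature, so the single equivalent of electrophile goes to the free 8-OH; argon keeps the hydroquinone from base-promoted air oxidation.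

## Compound list

1 | 1-(2,4,5-trimethoxyphenyl)ethanone | CC(=O)c1cc(OC)c(OC)cc1OC | starting material
2 | methyl 2,3,4-trimethoxybenzoate | COC(=O)c1ccc(OC)c(OC)c1OC | starting material
3 | 1-(2,4,5-trimethoxyphenyl)-3-(2,3,4-trimethoxyphenyl)propane-1,3-dione | COc1ccc(C(=O)CC(=O)c2cc(OC)c(OC)cc2OC)c(OC)c1OC | intermediate
4 | 1-(4-methoxy-3,6-dioxocyclohexa-1,4-dien-1-yl)-3-(2,3,4-trimethoxyphenyl)propane-1,3-dione (acylquinone) | COC1=CC(=O)C(C(=O)CC(=O)c2ccc(OC)c(OC)c2OC)=CC1=O | intermediate (not isolated)
5 | 7-methoxy-2-(2,3,4-trimethoxyphenyl)-4H-chromene-4,5,8-trione (chromenetrione) | COC1=CC(=O)C2=C(OC(=CC2=O)c2ccc(OC)c(OC)c2OC)C1=O | intermediate (not isolated)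
6 | 5,8-dihydroxy-7-methoxy-2-(2,3,4-trimethoxyphenyl)-4H-chromen-4-one | COc1ccc(-c2cc(=O)c3c(O)cc(OC)c(O)c3o2)c(OC)c1OC | intermediate
7 | serpyllin, 5-hydroxy-7,8-dimethoxy-2-(2,3,4-trimethoxyphenyl)-4H-chromen-4-one | COc1ccc(-c2cc(=O)c3c(O)cc(OC)c(OC)c3o2)c(OC)c1OC | target

## Step count and risk assessment

Total step count: 3. Longest linear sequence: 3 steps (1 → 3 → 6 → 7; 2 enters in step 1).

**Step 2 (key step, proposed new method).**
What may go wrong:
- (a) One-electron oxidation of the enolised 1,3-diketone by tetravalent cerium (inner-sphere oxidation of a cerium diketonate), leading to α-oxygenation, dimerisation or chain cleavage. The diketone is a good ligand for cerium and the carbonyl group on ring A raises that ring's oxidation potential.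
- (b) Slow O-closure, because the enol oxygen has to leave its internal hydrogen bond and rotate into reach of C8a, so that water or nitrate intercepts the acylquinone first.
- (c) Hydrolytic opening of the pyranone ring at the chromenetrione stage in the acidic aqueous medium.

Fallback, known chemistry throughout: it sets out from 2 and comes back to the route at 7, so that step 3 is bypassed as well. The lithium dianion of the catalogue compound 1-(2-hydroxy-3,4,6-trimethoxyphenyl)ethanone F1 (LiN(SiMe3)2, 3.2 equiv, THF, −78 → 23 °C) would be acylated by 2 in a Claisen condensation to give 1-(2-hydroxy-3,4,6-trimethoxyphenyl)-3-(2,3,4-trimethoxyphenyl)propane-1,3-dione F2. Acid-catalysed cyclodehydration (catalytic H2SO4, AcOH, 95 °C) can only go through the single free phenol and should give 5,7,8-trimethoxy-2-(2,3,4-trimethoxyphenyl)-4H-chromen-4-one F3. BCl3 (CH2Cl2, −78 → 0 °C) binds to the C4 carbonyl and should cleave only the peri 5-methoxy group, which gives 7.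

**Step 1.**
What may go wrong: slow acylation, because the ester carbonyl of 2 is deactivated by ortho and para methoxy groups and shielded by the ortho substituent. The enolate of 1 then has time for self-condensation (aldol addition to unreacted ketone) or is returned to 1 by proton transfer from the product.

Fallback: it sets out from 1 and comes back at 3. The lithium enolate of 1 (LiN(i-Pr)2, THF, −78 °C) would add to the far more electrophilic 2,3,4-trimethoxybenzaldehyde F4 to give racemic 3-hydroxy-1-(2,4,5-trimethoxyphenyl)-3-(2,3,4-trimethoxyphenyl)propan-1-one F5 (kinetic aldol addition, quenched cold with AcOH to avoid dehydration). Oxidation of this β-hydroxy ketone with 2-iodoxybenzoic acid (EtOAc, 75 °C) should give 3.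

**Step 3.**
What may go wrong: base-promoted air oxidation of the hydroquinone back to the quinone level before it is alkylated, and loss of mono-selectivity by slow methylation of the chelated 5-OH once the 8-OH has reacted.

Fallback: it sets out from 6 and comes back at 7. Exhaustive methylation ((CH3O)2SO2, 3 equiv, K2CO3, 4 equiv, acetone, reflux, Ar) makes selectivity irrelevant and should give 5,7,8-trimethoxy-2-(2,3,4-trimethoxyphenyl)-4H-chromen-4-one F6 (the same structure as F3). BCl3 (CH2Cl2, −78 → 0 °C) then removes only the 5-O-methyl group peri to the carbonyl and gives 7.

## Further compounds

F1 | step 2 | 1-(2-hydroxy-3,4,6-trimethoxyphenyl)ethanone | CC(=O)c1c(O)c(OC)c(OC)cc1OC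
F2 | step 2 | 1-(2-hydroxy-3,4,6-trimethoxyphenyl)-3-(2,3,4-trimethoxyphenyl)propane-1,3-dione | COc1ccc(C(=O)CC(=O)c2c(O)c(OC)c(OC)cc2OC)c(OC)c1OC
F3 | step 2 | 5,7,8-trimethoxy-2-(2,3,4-trimethoxyphenyl)-4H-chromen-4-one | COc1ccc(-c2cc(=O)c3c(OC)cc(OC)c(OC)c3o2)c(OC)c1OC
F4 | step 1 | 2,3,4-trimethoxybenzaldehyde | COc1ccc(C=O)c(OC)c1OC
F5 | step 1 | 3-hydroxy-1-(2,4,5-trimethoxyphenyl)-3-(2,3,4-trimethoxyphenyl)propan-1-one (racemic) | COc1ccc(C(O)CC(=O)c2cc(OC)c(OC)cc2OC)c(OC)c1OC
F6 | step 3 | 5,7,8-trimethoxy-2-(2,3,4-trimethoxyphenyl)-4H-chromen-4-one (same structure as F3) | COc1ccc(-c2cc(=O)c3c(OC)cc(OC)c(OC)c3o2)c(OC)c1OC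
A1 | alternative 1 | methyl (E)-3,5,7-trioxo-9-(2,3,4-trimethoxyphenyl)non-8-enoate | COC(=O)CC(=O)CC(=O)CC(=O)/C=C/c1ccc(OC)c(OC)c1OC
A2 | alternative 1 | (E)-1-(2,4,6-trihydroxyphenyl)-3-(2,3,4-trimethoxyphenyl)prop-2-en-1-one | COc1ccc(/C=C/C(=O)c2c(O)cc(O)cc2O)c(OC)c1OC
A3 | alternative 1 | 5,7-dihydroxy-2-(2,3,4-trimethoxyphenyl)-4H-chromen-4-one | COc1ccc(-c2cc(=O)c3c(O)cc(O)cc3o2)c(OC)c1OC
A4 | alternative 2 | 2-iodo-3,5,6-trimethoxyphenol | COc1cc(OC)c(OC)c(O)c1I
A5 | alternative 2 | 1-ethynyl-2,3,4-trimethoxybenzene | C#Cc1ccc(OC)c(OC)c1OC
A6 | alternative 2 | 5,7,8-trimethoxy-2-(2,3,4-trimethoxyphenyl)-4H-chromen-4-one | COc1ccc(-c2cc(=O)c3c(OC)cc(OC)c(OC)c3o2)c(OC)c1OC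
A7 | alternative 3 | methyl 2-(1-methoxy-2-oxopropyl)-4-oxo-6-(2,3,4-trimethoxyphenyl)-4H-pyran-3-carboxylate (racemic) | COC(=O)c1c(C(OC)C(C)=O)oc(-c2ccc(OC)c(OC)c2OC)cc1=O
A8 | alternative 3 | 5,7-dihydroxy-8-methoxy-2-(2,3,4-trimethoxyphenyl)-4H-chromen-4-one | COc1ccc(-c2cc(=O)c3c(O)cc(O)c(OC)c3o2)c(OC)c1OC
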